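**Plan**

Atom labels (target): C1 = CH–O‑angelate, C2 = CH2, C3 = CH–OH, C4 = quaternary cyclobutane carbon (CH3, C3), C5 and C7 = cyclobutane bridgeheads, C6 = cyclobutane CH, C8 = ketone carbon (on C7), C9 = CH2, C10 = CH–CH3 (on C5), C11 = C(CH3)(CH2OAc) joining C6 and C1.
Enabling feature: C1 is bonded to quaternary C11, whose CH2OAc is a reduced ester, so the seven‑membered ring C1–C2–C3–C4–C5(C7)–C6–C11 holds a β‑hydroxy ester retron; its two ends sit cis on the cyclobutane C4–C5–C6–C7.
Cuts: (a) angelate, acetate, silyl ether, ketal; (b) C11–C1 (samarium Reformatsky aldol, seven‑membered ring); (c) C6–C11 at a C6 cyclobutanone; (d) C5–C6 and C4–C7 by an intramolecular vinylketene–alkene [2+2], which gives the cyclobutane and the six‑membered ring of the bicyclo[3.1.1]heptane together; (e) the acyclic chain at C3–C2, C5=C4 and C9–C8.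
Forward: Roche ester → chain (C9–C8 by Negishi coupling, C5=C4 by Wittig, C3–C2 by allylboration) → [2+2] (bicyclic core) → C11 unit on C6 → seven‑membered ring → ester adjustments.
Stereochemistry: C10 from the (R)‑Roche ester; C3 from the allylborane; C4, C5, C7 relayed from C10 and the (E)‑alkene in the [2+2]; C6 by hydride delivery anti to the C4 arm; C11 and C1 in the key step under control of C3.

Key step: step 15

Remark: C11 before the key step and the geometry of the exocyclic C6=C11 bond are carried as mixtures because both are erased later; the SMILES of those compounds leave these elements undefined.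

**Route**

Step 1
Reactants: 1 methyl (R)-3-hydroxy-2-methylpropanoate
Product: 2 methyl (S)-3-iodo-2-methylpropanoate
Conditions: I2, PPh3, imidazole, CH2Cl2, 0 °C → rt
Reagents that add atoms: iodine [I][I]
Why: Appel-type iodination of the primary alcohol does not touch the α-stereocentre, whose descriptor changes from R to S only because iodine changes the CIP order.

Step 2
Reactants: 3 tert-butyl acetoacetate
Product: 4 tert-butyl (E)-3-(trifluoromethylsulfonyloxy)but-2-enoate
Conditions: Tf2O, aqueous Me4NOH, hexanes, 5–10 °C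
Reagents that add atoms: trifluoromethanesulfonic anhydride O=S(=O)(OS(=O)(=O)C(F)(F)F)C(F)(F)F
Why: O-Sulfonylation of the β-keto ester enolate with the non-chelating tetramethylammonium counter-ion should give the (E)-enol triflate, in which the methyl group is cis to the ester as the later γ-deprotonation requires.

Step 3
Reactants: 2 methyl (S)-3-iodo-2-methylpropanoate; 4 tert-butyl (E)-3-(trifluoromethylsulfonyloxy)but-2-enoate
Product: 6 1-tert-butyl 6-methyl (2E,5R)-3,5-dimethylhex-2-enedioate, via alkylzinc iodide 5 (not isolated)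
Conditions: Zn dust (activated with BrCH2CH2Br and Me3SiCl), DMF, rt; then 4, Pd(PPh3)4 (5 mol %), THF/DMF, rt → 45 °C
Reagents that add atoms: none
Why: Zinc insertion gives the ester-bearing alkylzinc iodide 5 (the stereocentre is not the metallated carbon), and Negishi coupling under zerovalent palladium joins C9 to C8 with retention of the alkene geometry.

Step 4
Reactants: 6 1-tert-butyl 6-methyl (2E,5R)-3,5-dimethylhex-2-enedioate
Product: 7 tert-butyl (2E,5R)-3,5-dimethyl-6-oxohex-2-enoate
Conditions: i-Bu2AlH (1.05 equiv), CH2Cl2, −78 °C; MeOH, aqueous potassium sodium tartrate (KNaC4H4O6)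
Reagents that add atoms: none
Why: Partial reduction with i-Bu2AlH at −78 °C stops at the aluminium hemiacetal of the saturated methyl ester, while the conjugated and bulky tert-butyl ester reacts much more slowly and the α-stereocentre is not epimerised.

Step 5
Reactants: 7 tert-butyl (2E,5R)-3,5-dimethyl-6-oxohex-2-enoate; 8 2-(triphenylphosphoranylidene)propanal
Product: 9 tert-butyl (2E,5R,6E)-3,5,7-trimethyl-8-oxoocta-2,6-dienoate
Conditions: toluene, 90 °C
Reagents that add atoms: none
Why: Wittig olefination with the formyl-stabilised ylide gives the (E)-trisubstituted enal under neutral conditions, placing the future C4 methyl cis to the chain, the geometry that the cycloaddition later turns into the C4 configuration.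

Step 6
Reactants: 9 tert-butyl (2E,5R,6E)-3,5,7-trimethyl-8-oxoocta-2,6-dienoate; 10 (+)-B-allyldiisopinocampheylborane
Product: 12 tert-butyl (2E,5R,6E,8R)-8-hydroxy-3,5,7-trimethylundeca-2,6,10-trienoate, via diisopinocampheylborinate 11 (not isolated)
Conditions: Et2O, −78 °C; then aqueous NaOH, 30% H2O2, 0 °C → rt
Reagents that add atoms: none
Why: Brown allylboration through a chair transition state, in which the reagent derived from (−)-α-pinene adds allyl to the Re face of the aldehyde and sets C3 as R under reagent control, the remote C10 centre being too far away to interfere.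

Step 7
Reactants: 12 tert-butyl (2E,5R,6E,8R)-8-hydroxy-3,5,7-trimethylundeca-2,6,10-trienoate
Product: 13 tert-butyl (2E,5R,6E,8R)-8-(tert-butyldimethylsilyloxy)-3,5,7-trimethylundeca-2,6,10-trienoate
Conditions: t-BuMe2SiCl, imidazole, DMF, rt
Reagents that add atoms: tert-butyldimethylsilyl chloride CC(C)(C)[Si](C)(C)Cl
Why: Standard silylation of the secondary allylic alcohol gives the ether that later steers the key ring closure and survives to the last step.

Step 8
Reactants: 13 tert-butyl (2E,5R,6E,8R)-8-(tert-butyldimethylsilyloxy)-3,5,7-trimethylundeca-2,6,10-trienoate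
Product: 15 (2E,5R,6E,8R)-8-(tert-butyldimethylsilyloxy)-3,5,7-trimethylundeca-2,6,10-trienoic acid, via trimethylsilyl ester 14 (not isolated)
Conditions: Me3SiOTf, 2,6-lutidine, CH2Cl2, 0 °C; then pH 7 buffer
Reagents that add atoms: none
Why: Silyl triflate cleavage of the tert-butyl ester (loss of isobutene from the O-silylated ester) runs under 2,6-lutidine buffering that leaves the allylic silyl ether and the alkenes untouched, and water then hydrolyses the silyl ester 14.

Step 9
Reactants: 15 (2E,5R,6E,8R)-8-(tert-butyldimethylsilyloxy)-3,5,7-trimethylundeca-2,6,10-trienoic acid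
Product: 18 bicyclo[3.1.1]heptane C6-cyclobutanone with C8 methylidene, via acid chloride 16 (not isolated), via vinylketene 17 (not isolated)
Conditions: Me2C=C(Cl)NMe2, CH2Cl2, 0 °C → rt; then slow addition to Et3N, toluene, 110 °C (high dilution)
Reagents that add atoms: none
Why: Intramolecular ketene–alkene [2+2] cycloaddition of a vinylketene, the closure known for geranoyl chloride: 1,4-dehydrochlorination of 16 at the γ-methyl gives 17, its carbonyl carbon bonds to the less substituted alkene carbon C5 and its α-carbon C7 to C4, the suprafacial addition turns the (E)-alkene into C4 with its methyl syn to the new C8–C10 bridge and the arm anti, and 1,3-allylic strain between the C10 substituents and that methyl puts C10–H toward C4 and the C10 methyl toward the carbonyl bridge, so that the Roche centre fixes C5, C7 and C4.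

Step 10
Reactants: 18 bicyclo[3.1.1]heptane C6-cyclobutanone with C8 methylidene; 19 methyl 2-(trimethylsilyl)acetate
Product: 21 exocyclic C6=C11 enoate (E/Z mixture), via lithiated silylacetate 20 (not isolated)
Conditions: LiN(i-Pr)2, 19, THF, −78 °C; then 18, −78 °C → rt
Reagents that add atoms: none
Why: Peterson olefination, in which the small and very nucleophilic lithium enolate 20 adds to the strained cyclobutanone (which cannot enolise because both α-carbons are bridgeheads) and the β-silyl alkoxide eliminates to the exocyclic enoate, whose geometry is irrelevant.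

Step 11
Reactants: 21 exocyclic C6=C11 enoate (E/Z mixture)
Product: 22 methyl ester with C6–H syn to the C8–C10 bridge and the CH2CO2CH3 chain cis to the C4 arm
Conditions: Cu(OAc)2·H2O (5 mol %), 1,2-bis(diphenylphosphino)benzene (5 mol %), (HMe2Si)2O, t-BuOH, toluene, rt
Reagents that add atoms: none
Why: Copper hydride conjugate reduction of a β,β-disubstituted enoate, polar and therefore free of the radical ring-opening that electron-transfer reductants could cause, leaves the two unconjugated alkenes alone and should deliver hydride to C6 from the face of the C8–C10 bridge because the other face is covered by the branched silyloxybutenyl arm on C4, which places the acetate chain cis to that arm.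

Step 12
Reactants: 22 methyl ester with C6–H syn to the C8–C10 bridge and the CH2CO2CH3 chain cis to the C4 arm
Product: 24 methyl 2-(C6-yl)propanoate (both C11 epimers), via lithium enolate 23 (not isolated)
Conditions: LiN(i-Pr)2, THF, −78 °C; MeI, −78 → 0 °C
Reagents that add atoms: iodomethane [CH3]I
Why: Ester enolate alkylation with iodomethane installs the C11 methyl group as both C11 epimers, which does not matter because this centre is erased in the next steps.

Step 13
Reactants: 24 methyl 2-(C6-yl)propanoate (both C11 epimers)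
Product: 26 methyl 2-bromo-2-(C6-yl)propanoate (both C11 epimers), via lithium enolate 25 (not isolated)
Conditions: LiN(i-Pr)2, THF, −78 °C; BrCCl2CCl2Br, −78 °C
Reagents that add atoms: 1,2-dibromo-1,1,2,2-tetrachloroethane BrC(Cl)(Cl)C(Cl)(Cl)Br
Why: Enolate bromination with a positive-bromine donor gives the tertiary α-bromo ester as both epimers, each of which leads to the same enolate in the key step.

Step 14
Reactants: 26 methyl 2-bromo-2-(C6-yl)propanoate (both C11 epimers)
Product: 28 keto aldehyde with C1 aldehyde arm and C8 ketone, via bis-ozonide 27 (not isolated)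
Conditions: O3, CH2Cl2, −78 °C; then Me2S, −78 °C → rt
Reagents that add atoms: ozone [O-][O+]=O
Why: Ozonolysis with reductive work-up cleaves the two electron-rich terminal alkenes together, the vinyl group to the C1 aldehyde and the methylidene to the C8 ketone, and leaves the tertiary bromide and the silyl ether alone.

Step 15
Reactants: 28 keto aldehyde with C1 aldehyde arm and C8 ketone
Product: 30 tricyclic β-hydroxy ester, via samarium enolate 29 (not isolated)
Conditions: SmI2 (2.5 equiv, 0.1 mol/L in THF), −78 °C, slow addition of 28 in THF; aqueous NH4Cl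
Reagents that add atoms: none
Why: Two single-electron transfers from samarium diiodide cleave the C11–Br bond of either epimer, first to a planar α-ester radical and then to one trivalent samarium enolate 29, which adds to the tethered aldehyde through a samarium-bridged six-membered (Zimmerman–Traxler) transition state and gives the aldolate. The closest known reaction type is the SmI2-mediated intramolecular Reformatsky-type aldol used to close medium carbocycles. The seven-membered ring C1–C2–C3–C4–C5–C6–C11 closes in the 7-exo-trig mode, C11 attacking the aldehyde carbon C1. C11 is set by which face of the enolate (which rotamer about C6–C11) meets the aldehyde and C1 by the aldehyde face, and both follow from a chair in which C2 and C6 are equatorial on the chelate ring, the ester carbon is on the outer position and the C11 methyl on the inner one. The step needs the ester on the flank of C7 (the flank of the C3 oxygen) and the new hydroxyl on the flank of C5, trans to both, and this is the outcome of that chair when the forming C3–C2–C1–C11 bridge twists so that C3–H, not the bulky C3 silyloxy group, turns toward the C4 methyl, so the existing C3 centre is the controlling element while the cis placement of the two arms on the cyclobutane secures the closure itself. Chemoselectivity rests on the bromide being reduced at −78 °C far faster than the aldehyde or the C8 ketone, on reduction of the α-ester radical outrunning opening of the cyclobutane, on the ketone being out of reach of the enolate (only a four-membered ring could form) and on the neutral medium sparing the β-silyloxy aldehyde.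

Step 16
Reactants: 30 tricyclic β-hydroxy ester
Product: 31 C8 ethylene ketal of the tricyclic β-hydroxy ester
Conditions: HOCH2CH2OH, PPTS (catalytic), benzene, reflux (Dean–Stark)
Reagents that add atoms: ethane-1,2-diol OCCO
Why: Acid-catalysed ketalisation with azeotropic removal of water masks the only ketone so that the ester can be reduced, the β-hydroxy ester having no α-hydrogen through which it could dehydrate.

Step 17
Reactants: 31 C8 ethylene ketal of the tricyclic β-hydroxy ester
Product: 32 diol with C1–OH and C11–CH2OH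
Conditions: LiAlH4, THF, 0 °C → rt; aqueous NaOH work-up
Reagents that add atoms: none
Why: Hydride reduction of the neopentyl ester with LiAlH4 gives the primary alcohol, the ketal and the silyl ether being inert to hydride.

Step 18
Reactants: 32 diol with C1–OH and C11–CH2OH
Product: 33 primary acetate with free C1–OH
Conditions: Ac2O, pyridine, CH2Cl2, 0 °C
Reagents that add atoms: acetic anhydride CC(=O)OC(C)=O
Why: Selective acetylation, the primary hydroxyl reacting much faster than the secondary neopentyl hydroxyl at C1 when no acyl-transfer catalyst is used.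

Step 19
Reactants: 33 primary acetate with free C1–OH; 34 angelic acid
Product: 36 C1 angelate with C3 silyl ether and C8 ketal, via mixed anhydride 35 (not isolated)
Conditions: 34, 2,4,6-Cl3C6H2COCl, Et3N, toluene, rt; then 33, 80 °C
Reagents that add atoms: none
Why: Yamaguchi esterification through the mixed anhydride 35 acylates the hindered C1 hydroxyl on heating, and leaving out 4-(dimethylamino)pyridine avoids the conjugate-addition pathway that isomerises angelates to tiglates.

Step 20
Reactants: 36 C1 angelate with C3 silyl ether and C8 ketal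
Product: 37 CNP0212099.1
Conditions: 48% aqueous HF, MeCN, 0 °C → rt
Reagents that add atoms: water O
Why: Aqueous HF in acetonitrile cleaves the hindered silyl ether by fluoride attack at silicon and, being aqueous acid, hydrolyses the dioxolane in the same operation, conditions under which the acetate and the angelate are stable.

**Compound list**

1 | methyl (R)-3-hydroxy-2-methylpropanoate | C[C@H](CO)C(=O)OC | starting material
2 | methyl (S)-3-iodo-2-methylpropanoate | C[C@H](C[I])C(=O)OC | intermediate
3 | tert-butyl acetoacetate | CC(=O)CC(=O)OC(C)(C)C | starting material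
4 | tert-butyl (E)-3-(trifluoromethylsulfonyloxy)but-2-enoate | C/C(OS(=O)(=O)C(F)(F)F)=C\C(=O)OC(C)(C)C | intermediate
5 | (S)-(3-methoxy-2-methyl-3-oxopropyl)zinc iodide (not isolated) | C[C@H](C[Zn]I)C(=O)OC | intermediate
6 | 1-tert-butyl 6-methyl (2E,5R)-3,5-dimethylhex-2-enedioate | C[C@H](C/C(C)=C/C(=O)OC(C)(C)C)C(=O)OC | intermediate
7 | tert-butyl (2E,5R)-3,5-dimethyl-6-oxohex-2-enoate | C[C@H](C/C(C)=C/C(=O)OC(C)(C)C)C=O | intermediate
8 | 2-(triphenylphosphoranylidene)propanal | CC(C=O)=P(c1ccccc1)(c1ccccc1)c1ccccc1 | starting material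
9 | tert-butyl (2E,5R,6E)-3,5,7-trimethyl-8-oxoocta-2,6-dienoate | C[C@H](C/C(C)=C/C(=O)OC(C)(C)C)/C=C(\C)C=O | intermediate
10 | (+)-B-allyldiisopinocampheylborane (from (−)-α-pinene) | C=CCB([C@H]1C[C@H]2C[C@@H]([C@@H]1C)C2(C)C)[C@H]1C[C@H]2C[C@@H]([C@@H]1C)C2(C)C | starting material
11 | diisopinocampheylborinate of alcohol 12 (not isolated) | C=CC[C@@H](OB([C@H]1C[C@H]2C[C@@H]([C@@H]1C)C2(C)C)[C@H]1C[C@H]2C[C@@H]([C@@H]1C)C2(C)C)/C(C)=C/[C@H](C)C/C(C)=C/C(=O)OC(C)(C)C | intermediate
12 | tert-butyl (2E,5R,6E,8R)-8-hydroxy-3,5,7-trimethylundeca-2,6,10-trienoate | C=CC[C@@H](O)/C(C)=C/[C@H](C)C/C(C)=C/C(=O)OC(C)(C)C | intermediate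
13 | tert-butyl (2E,5R,6E,8R)-8-(tert-butyldimethylsilyloxy)-3,5,7-trimethylundeca-2,6,10-trienoate | C=CC[C@@H](O[Si](C)(C)C(C)(C)C)/C(C)=C/[C@H](C)C/C(C)=C/C(=O)OC(C)(C)C | intermediate
14 | trimethylsilyl ester of acid 15 (not isolated) | C=CC[C@@H](O[Si](C)(C)C(C)(C)C)/C(C)=C/[C@H](C)C/C(C)=C/C(=O)O[Si](C)(C)C | intermediate
15 | (2E,5R,6E,8R)-8-(tert-butyldimethylsilyloxy)-3,5,7-trimethylundeca-2,6,10-trienoic acid | C=CC[C@@H](O[Si](C)(C)C(C)(C)C)/C(C)=C/[C@H](C)C/C(C)=C/C(=O)O | intermediate
16 | acid chloride of 15 (not isolated) | C=CC[C@@H](O[Si](C)(C)C(C)(C)C)/C(C)=C/[C@H](C)C/C(C)=C/C(=O)Cl | intermediate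
17 | (5R,6E,8R)-8-(tert-butyldimethylsilyloxy)-5,7-dimethyl-3-methylideneundeca-1,6,10-trien-1-one, vinylketene (not isolated) | C=CC[C@@H](O[Si](C)(C)C(C)(C)C)/C(C)=C/[C@H](C)CC(=C)C=C=O | intermediate
18 | 7-[(1R)-1-(tert-butyldimethylsilyloxy)but-3-en-1-yl]-4,7-dimethyl-2-methylidenebicyclo[3.1.1]heptan-6-one; in target labels C6 = C=O, C8 = C=CH2, C4 methyl syn to the C8–C10 bridge and arm anti, C10 methyl on the side of C6 | C=CC[C@@H](O[Si](C)(C)C(C)(C)C)[C@]1(C)[C@@H]2C(=O)[C@H]1C(=C)C[C@H]2C | intermediate
19 | methyl 2-(trimethylsilyl)acetate | COC(=O)C[Si](C)(C)C | starting material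
20 | lithium enolate of 19 (not isolated) | C[Si](C)(C)C=C(OC)O[Li] | intermediate
21 | methyl 2-(bicyclic C6-ylidene)acetate, exocyclic C6=C11, E/Z mixture, otherwise as 18 | C=CC[C@@H](O[Si](C)(C)C(C)(C)C)[C@]1(C)[C@@H]2C(=CC(=O)OC)[C@H]1C(=C)C[C@H]2C | intermediate
22 | methyl 2-(bicyclic C6-yl)acetate; C6–H syn to the C8–C10 bridge, CH2CO2CH3 cis to the C4 arm | C=CC[C@@H](O[Si](C)(C)C(C)(C)C)[C@]1(C)[C@@H]2[C@@H]([C@H]1C(=C)C[C@H]2C)CC(=O)OC | intermediate
23 | lithium enolate of 22 (not isolated) | C=CC[C@@H](O[Si](C)(C)C(C)(C)C)[C@]1(C)[C@@H]2[C@@H]([C@H]1C(=C)C[C@H]2C)C=C(OC)O[Li] | intermediate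
24 | methyl 2-(bicyclic C6-yl)propanoate, both C11 epimers | C=CC[C@@H](O[Si](C)(C)C(C)(C)C)[C@]1(C)[C@@H]2[C@@H]([C@H]1C(=C)C[C@H]2C)C(C)C(=O)OC | intermediate
25 | lithium enolate of 24 (not isolated) | C=CC[C@@H](O[Si](C)(C)C(C)(C)C)[C@]1(C)[C@@H]2[C@@H]([C@H]1C(=C)C[C@H]2C)C(C)=C(OC)O[Li] | intermediate
26 | methyl 2-bromo-2-(bicyclic C6-yl)propanoate, both C11 epimers | C=CC[C@@H](O[Si](C)(C)C(C)(C)C)[C@]1(C)[C@@H]2[C@@H]([C@H]1C(=C)C[C@H]2C)C(C)(Br)C(=O)OC | intermediate
27 | bis(1,2,4-trioxolane) of 26 at the vinyl group and at C8 (not isolated) | C1(OOCO1)C[C@@H](O[Si](C)(C)C(C)(C)C)[C@]2(C)[C@@H]3[C@@H]([C@H]2C4(OOCO4)C[C@H]3C)C(C)(Br)C(=O)OC | intermediate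
28 | keto aldehyde: C1HO–C2H2–C3H(OTBS) arm on C4, C8 ketone, C6 bearing C(CH3)(Br)CO2CH3 (both epimers) | O=CC[C@@H](O[Si](C)(C)C(C)(C)C)[C@]1(C)[C@@H]2[C@@H]([C@H]1C(=O)C[C@H]2C)C(C)(Br)C(=O)OC | intermediate
29 | samarium enolate from 28, C11=C(OCH3)OSmI2 (not isolated) | O=CC[C@@H](O[Si](C)(C)C(C)(C)C)[C@]1(C)[C@@H]2[C@@H]([C@H]1C(=O)C[C@H]2C)C(C)=C(OC)O[Sm](I)I | intermediate
30 | tricyclic β-hydroxy ester: seven-membered ring closed, C1–OH, C3–OTBS, C8 ketone, C11 with CH3 and CO2CH3, all centres as in the target | O[C@@H]1C[C@@H](O[Si](C)(C)C(C)(C)C)[C@]2(C)[C@@H]3[C@@H]([C@H]2C(=O)C[C@H]3C)[C@@]1(C)C(=O)OC | intermediate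
31 | C8 ethylene ketal of 30 | O[C@@H]1C[C@@H](O[Si](C)(C)C(C)(C)C)[C@]2(C)[C@@H]3[C@@H]([C@H]2C4(OCCO4)C[C@H]3C)[C@@]1(C)C(=O)OC | intermediate
32 | diol: C1–OH and C11–CH2OH, C3–OTBS, C8 ketal | O[C@@H]1C[C@@H](O[Si](C)(C)C(C)(C)C)[C@]2(C)[C@@H]3[C@@H]([C@H]2C4(OCCO4)C[C@H]3C)[C@@]1(C)CO | intermediate
33 | primary acetate: C11–CH2OAc, free C1–OH, C3–OTBS, C8 ketal | O[C@@H]1C[C@@H](O[Si](C)(C)C(C)(C)C)[C@]2(C)[C@@H]3[C@@H]([C@H]2C4(OCCO4)C[C@H]3C)[C@@]1(C)COC(C)=O | intermediate
34 | angelic acid, (Z)-2-methylbut-2-enoic acid | C/C=C(/C)C(=O)O | starting material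
35 | angelic 2,4,6-trichlorobenzoic anhydride (not isolated) | C/C=C(/C)C(=O)OC(=O)c1c(Cl)cc(Cl)cc1Cl | intermediate
36 | C1 angelate, C11–CH2OAc, C3–OTBS, C8 ketal | C/C=C(/C)C(=O)O[C@@H]1C[C@@H](O[Si](C)(C)C(C)(C)C)[C@]2(C)[C@@H]3[C@@H]([C@H]2C4(OCCO4)C[C@H]3C)[C@@]1(C)COC(C)=O | intermediate
37 | CNP0212099.1: C1 angelate, C3–OH, C8 ketone, C11–CH2OAc | C/C=C(/C)C(=O)O[C@@H]1C[C@@H](O)[C@]2(C)[C@@H]3[C@@H]([C@H]2C(=O)C[C@H]3C)[C@@]1(C)COC(C)=O | target

**Step count**

Total: 20 steps. Longest linear sequence: 19 steps (from 1 through steps 1 and 3–20; step 2 prepares coupling partner 4).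

**Steps most likely to fail**

Step 15. What may go wrong: the bridge closes slowly, so that the samarium enolate is protonated or the α-ester radical fragments the cyclobutane before closure; or the enolate, whose geometry the electron-transfer route does not define, closes through the other twist with poor facial selectivity at C11 and C1. The fallback is a copper hydride reductive aldol, which forms the same bond and ring from a copper enolate without radical intermediates. It sets out from 22. Enolate aminomethylation (LiN(i-Pr)2, then dimethyl(methylidene)ammonium iodide) should give Mannich base F15. N-Methylation and elimination (MeI, then DBU) should give α-methylene ester F16. Ozonolysis stopped at the end point of the two electron-rich alkenes (the acrylate reacts much more slowly), then Me2S, should give keto aldehyde F17. [(Ph3P)CuH]6 in toluene at −40 °C should add hydride to the methylidene carbon, which becomes the C11 methyl, and the copper enolate should close onto the aldehyde. The fallback comes back to the route at 30.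

Step 11. What may go wrong: hydride is delivered to C6 from the face of the C4 arm (poor or reversed facial selectivity), which would put the acetate chain trans to the arm and make the ring closure impossible. The fallback uses the C3 oxygen as an anchor, so that C11 can only be bonded to C6 on the face of the arm. It sets out from 12. Acylation (propanoic anhydride, DMAP) should give propanoate F8, and Me3SiOTf/2,6-lutidine then water should give acid F9. The conditions of step 9 should give cyclobutanone F10. LiN(i-Pr)2 at −78 °C forms the ester enolate (the ketone has no enolisable hydrogen), which should add to the C6 carbonyl and give the seven-membered hydroxy lactone F11. ClC(O)CO2CH3/DMAP should give methyl oxalate F12. Bu3SnH/AIBN in toluene at 110 °C should remove the tertiary C6 oxygen by radical deoxygenation to give lactone F13; the C6 radical, tied to the arm through the lactone, can take hydrogen only from the bridge face. NaOMe in MeOH should open it to hydroxy ester F14, and silylation (t-BuMe2SiOTf, 2,6-lutidine) comes back to the route at 24.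

Step 9. What may go wrong: the [2+2] is slowed by the branched, inductively deactivated alkene terminus, so that oligomerisation of the ketene takes over, or facial control by C10 is eroded. The fallback runs the cycloaddition on the smaller primary silyl ether and builds the C3 carbinol afterwards on the bicycle. It sets out from 9. Luche reduction (NaBH4, CeCl3·7H2O, MeOH) should give allylic alcohol F1, and t-BuMe2SiCl/imidazole should give silyl ether F2. Me3SiOTf/2,6-lutidine then water should give acid F3, and the conditions of step 9 should give cyclobutanone F4. HF·pyridine should give primary alcohol F5, and Dess–Martin periodinane should give neopentyl aldehyde F6. Reagent 10, then NaOH/H2O2, should add to the aldehyde and not to the hindered ketone, giving homoallylic alcohol F7. Silylation (t-BuMe2SiOTf, 2,6-lutidine) comes back to the route at 18.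

**Further compounds**

F1 | step 9 | tert-butyl (2E,5R,6E)-8-hydroxy-3,5,7-trimethylocta-2,6-dienoate | C[C@H](C/C(C)=C/C(=O)OC(C)(C)C)/C=C(\C)CO
F2 | step 9 | tert-butyl (2E,5R,6E)-8-(tert-butyldimethylsilyloxy)-3,5,7-trimethylocta-2,6-dienoate | C[C@H](C/C(C)=C/C(=O)OC(C)(C)C)/C=C(\C)CO[Si](C)(C)C(C)(C)C
F3 | step 9 | (2E,5R,6E)-8-(tert-butyldimethylsilyloxy)-3,5,7-trimethylocta-2,6-dienoic acid | C[C@H](C/C(C)=C/C(=O)O)/C=C(\C)CO[Si](C)(C)C(C)(C)C
F4 | step 9 | C6-cyclobutanone with CH2OTBS on C4 (anti to the C8–C10 bridge), C8 methylidene, centres as in 18 | CC(C)(C)[Si](C)(C)OC[C@]1(C)[C@@H]2C(=O)[C@H]1C(=C)C[C@H]2C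
F5 | step 9 | C6-cyclobutanone with CH2OH on C4 | OC[C@]1(C)[C@@H]2C(=O)[C@H]1C(=C)C[C@H]2C
F6 | step 9 | C6-cyclobutanone with CHO on C4 | O=C[C@]1(C)[C@@H]2C(=O)[C@H]1C(=C)C[C@H]2C
F7 | step 9 | C6-cyclobutanone with (1R)-1-hydroxybut-3-enyl on C4 (desilyl 18) | C=CC[C@@H](O)[C@]1(C)[C@@H]2C(=O)[C@H]1C(=C)C[C@H]2C
F8 | step 11 | tert-butyl (2E,5R,6E,8R)-3,5,7-trimethyl-8-(propanoyloxy)undeca-2,6,10-trienoate | C=CC[C@@H](OC(=O)CC)/C(C)=C/[C@H](C)C/C(C)=C/C(=O)OC(C)(C)C
F9 | step 11 | (2E,5R,6E,8R)-3,5,7-trimethyl-8-(propanoyloxy)undeca-2,6,10-trienoic acid | C=CC[C@@H](OC(=O)CC)/C(C)=C/[C@H](C)C/C(C)=C/C(=O)O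
F10 | step 11 | C6-cyclobutanone with (1R)-1-(propanoyloxy)but-3-enyl on C4, otherwise as 18 | C=CC[C@@H](OC(=O)CC)[C@]1(C)[C@@H]2C(=O)[C@H]1C(=C)C[C@H]2C
F11 | step 11 | seven-membered hydroxy lactone O3–C(=O)–C11H(CH3)–C6(OH), C6–OH syn to the C8–C10 bridge, C11 epimers | C=CC[C@@H](O3)[C@]1(C)[C@@H]2[C@]([C@H]1C(=C)C[C@H]2C)(O)C(C)C3=O
F12 | step 11 | methyl oxalate of the C6 hydroxyl of F11 | C=CC[C@@H](O3)[C@]1(C)[C@@H]2[C@]([C@H]1C(=C)C[C@H]2C)(OC(=O)C(=O)OC)C(C)C3=O
F13 | step 11 | seven-membered lactone O3–C(=O)–C11H(CH3)–C6H, C6–H syn to the C8–C10 bridge, C11 epimers | C=CC[C@@H](O3)[C@]1(C)[C@@H]2[C@@H]([C@H]1C(=C)C[C@H]2C)C(C)C3=O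
F14 | step 11 | methyl 2-(bicyclic C6-yl)propanoate with free C3–OH (desilyl 24) | C=CC[C@@H](O)[C@]1(C)[C@@H]2[C@@H]([C@H]1C(=C)C[C@H]2C)C(C)C(=O)OC
F15 | step 15 | methyl 3-(dimethylamino)-2-(bicyclic C6-yl)propanoate, Mannich base of 22 | C=CC[C@@H](O[Si](C)(C)C(C)(C)C)[C@]1(C)[C@@H]2[C@@H]([C@H]1C(=C)C[C@H]2C)C(CN(C)C)C(=O)OC
F16 | step 15 | methyl 2-(bicyclic C6-yl)acrylate | C=CC[C@@H](O[Si](C)(C)C(C)(C)C)[C@]1(C)[C@@H]2[C@@H]([C@H]1C(=C)C[C@H]2C)C(=C)C(=O)OC
F17 | step 15 | keto aldehyde with C1 aldehyde arm, C8 ketone and C6 bearing C(=CH2)CO2CH3 | O=CC[C@@H](O[Si](C)(C)C(C)(C)C)[C@]1(C)[C@@H]2[C@@H]([C@H]1C(=O)C[C@H]2C)C(=C)C(=O)OC
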